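**Retrosynthetic overview**
- The strategy rests on one feature: the two hydrogen-bonded phenols, on C5 of flavone ring A and on C5'' of flavanone ring A'', each lie peri to a pyranone carbonyl (C4=O and C4''=O). Both C–O bonds are therefore made last, in one ketone-directed C–H hydroxylation of the 5,5''-dideoxy 4'''-acetate, and the acetate is then removed.
- The dideoxy precursor comes from a 3-unsubstituted chromone and 4-acetoxyphenylboronic acid by asymmetric conjugate addition, which attaches ring B'' and sets C2''.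
- The chromone ring C'' is closed from an ortho-hydroxyacetophenone, made by C-acylation (para to OMe) of a phenol on the diaryl ether.
- Flavone ring C is closed by Claisen condensation and cyclodehydration of paeonol with a diaryl ether ester; the ether comes from an SNAr reaction and a Dakin oxidation.
- Order: diaryl ether (rings B and A''), then ring C onto ring A, then ring C'', then ring B''; the key step closes no ring.

Key step: step 7

Assumption: the pyridine–oxazoline palladium catalyst is taken to show on the chromone of step 6 the facial preference known for simple chromones and cyclic enones, where the (S)-ligand gives (R)-products, so the (R)-ligand is specified for the (2''S) centre; this is to be confirmed by circular dichroism against known (2S)-flavanones.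

Step 1
Reactants: 1 methyl 4-hydroxybenzoate; 2 4-fluoro-3-methoxybenzaldehyde
Product: 3 methyl 4-(4-formyl-2-methoxyphenoxy)benzoate
Conditions: K2CO3, DMF, 110 °C
Reagents that add atoms: none
Why: Nucleophilic aromatic substitution (SNAr), in which the para-formyl group stabilises the Meisenheimer adduct of 2 and fluoride leaves, so the phenoxide of 1 should form the diaryl ether while carbonate leaves the methyl ester alone.

Step 2
Reactants: 3 methyl 4-(4-formyl-2-methoxyphenoxy)benzoate
Product: 5 methyl 4-(4-hydroxy-2-methoxyphenoxy)benzoate, via aryl formate 4 (not isolated)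
Conditions: mCPBA, CH2Cl2, 0 °C → rt; aq. NaHCO3 wash; then K2CO3 (cat.), MeOH, rt
Reagents that add atoms: meta-chloroperoxybenzoic acid, O=C(OO)c1cccc(Cl)c1
Why: Dakin oxidation run as a Baeyer–Villiger reaction, in which the aryl group para to the aryloxy donor migrates in the Criegee adduct to give formate 4, and catalytic carbonate in methanol then cleaves the formate while exchange at the methyl benzoate is degenerate.

Step 3
Reactants: 5 methyl 4-(4-hydroxy-2-methoxyphenoxy)benzoate; 6 paeonol (2'-hydroxy-4'-methoxyacetophenone)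
Product: 8 2-[4-(4-hydroxy-2-methoxyphenoxy)phenyl]-7-methoxy-4H-chromen-4-one, via 1,3-diketone 7 (not isolated)
Conditions: LiN(SiMe3)2 (4.5 equiv), THF, −78 °C → rt; AcOH quench, evaporate; then AcOH, H2SO4 (cat.), 95 °C
Reagents that add atoms: none
Why: Crossed Claisen condensation followed by acid cyclodehydration (the ester variant of the Baker–Venkataraman flavone synthesis), in which the dianion of 6 is acylated on carbon by the non-enolisable ester 5, carried as its lithium phenoxide, and the ortho-hydroxyaryl diketone 7 closes ring C by attack of the phenol on the distal carbonyl and loss of water.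

Step 4
Reactants: 8 2-[4-(4-hydroxy-2-methoxyphenoxy)phenyl]-7-methoxy-4H-chromen-4-one
Product: 9 2-[4-(5-acetyl-4-hydroxy-2-methoxyphenoxy)phenyl]-7-methoxy-4H-chromen-4-one
Conditions: BF3·OEt2, AcOH, 90 °C; then aq. NaHCO3
Reagents that add atoms: acetic acid, CC(=O)O
Why: BF3-mediated Friedel–Crafts (Fries-type) C-acylation of a phenol, which should go only to the position ortho to OH and para to OMe on the one electron-rich ring, since the other ortho site is flanked by OMe and the flavone rings are deactivated by the BF3-complexed pyranone.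

Step 5
Reactants: 9 2-[4-(5-acetyl-4-hydroxy-2-methoxyphenoxy)phenyl]-7-methoxy-4H-chromen-4-one
Product: 11 7-methoxy-2-{4-[(7-methoxy-4-oxo-4H-chromen-6-yl)oxy]phenyl}-4H-chromen-4-one, via enaminone 10 (not isolated)
Conditions: Me2NCH(OMe)2 (3 equiv), toluene, 100 °C; evaporate; then conc. HCl, CH2Cl2, rt
Reagents that add atoms: N,N-dimethylformamide dimethyl acetal, COC(OC)N(C)C
Why: Enaminone route to chromones, in which the acetal condenses with the methyl ketone to give vinylogous amide 10 and acid then promotes conjugate addition of the ortho phenol and loss of dimethylamine, closing ring C'' (6-endo-trig) without affecting the flavone.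

Step 6
Reactants: 11 7-methoxy-2-{4-[(7-methoxy-4-oxo-4H-chromen-6-yl)oxy]phenyl}-4H-chromen-4-one; 12 4-acetoxyphenylboronic acid
Product: 13 (S)-4-{7-methoxy-6-[4-(7-methoxy-4-oxo-4H-chromen-2-yl)phenoxy]-4-oxochroman-2-yl}phenyl acetate
Conditions: Pd(OCOCF3)2 (10 mol%), (R)-t-BuPyOX [(R)-4-tert-butyl-2-(pyridin-2-yl)-4,5-dihydrooxazole] (12 mol%), NH4PF6 (30 mol%), H2O (5 equiv), ClCH2CH2Cl, 60 °C
Reagents that add atoms: none
Why: Palladium-catalysed asymmetric conjugate addition of an arylboronic acid to a chromone, in which the cationic aryl–palladium complex inserts the unsubstituted C2''=C3'' bond (the 2-aryl-substituted flavone enone is too hindered to insert), water protonates the palladium enolate, and the tert-butyl group of the (R)-ligand shields one face so that the aryl group is delivered to the face that gives the (2''S) centre.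

Step 7
Reactants: 13 (S)-4-{7-methoxy-6-[4-(7-methoxy-4-oxo-4H-chromen-2-yl)phenoxy]-4-oxochroman-2-yl}phenyl acetate
Product: 15 (S)-4-{5-hydroxy-6-[4-(5-hydroxy-7-methoxy-4-oxo-4H-chromen-2-yl)phenoxy]-7-methoxy-4-oxochroman-2-yl}phenyl acetate, via bis(trifluoroacetate) 14 (not isolated)
Conditions: [RuCl2(p-cymene)]2 (10 mol%), PhI(OCOCF3)2 (3 equiv, in portions), CF3CO2H/(CF3CO)2O 3:1, 80 °C; then H2O, THF, rt
Reagents that add atoms: [bis(trifluoroacetoxy)iodo]benzene, O=C(OI(OC(=O)C(F)(F)F)c1ccccc1)C(F)(F)F
Why: Each pyranone carbonyl binds a cationic ruthenium trifluoroacetate and directs carboxylate-assisted metalation of its own peri C–H bond (C5–H and C5''–H) through a five-membered ruthenacycle; PhI(OCOCF3)2 oxidises the metallacycle to tetravalent ruthenium, C–O reductive elimination gives the two aryl trifluoroacetates of 14, and water hydrolyses them to the chelated phenols. The closest known reaction is the ruthenium-catalysed ketone-directed ortho C–H hydroxylation of aryl ketones, demonstrated at C5 of chromones and flavones and on cyclic aryl alkyl ketones. No ring is closed and no stereocentre is formed; the existing C2'' centre is not involved, and ruthenium is preferred to palladium because divalent palladium could dehydrogenate ring C''. Site selectivity is needed at two positions and is fixed by geometry, since each ketone has exactly one peri C–H bond and neither C3 nor the ring B positions can reach a five-membered chelate. Chemoselectivity against electrophilic oxidation of the diaryl ether by the trivalent iodine reagent rests on the acyl-type substituent carried by rings A, B and A'' and on the acetate on ring B'', and the acetate also disfavours acid-induced opening of ring C'' at the benzylic C2''–O bond.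

Step 8
Reactants: 15 (S)-4-{5-hydroxy-6-[4-(5-hydroxy-7-methoxy-4-oxo-4H-chromen-2-yl)phenoxy]-7-methoxy-4-oxochroman-2-yl}phenyl acetate
Product: 16 (S)-5-hydroxy-6-[4-(5-hydroxy-7-methoxy-4-oxo-4H-chromen-2-yl)phenoxy]-2-(4-hydroxyphenyl)-7-methoxychroman-4-one (CNP0202121.1)
Conditions: HCl (1.25 M in MeOH), rt
Reagents that add atoms: none
Why: Acid-catalysed transesterification of an aryl acetate with methanol, which should free the 4'''-phenol without touching the methyl ethers or the diaryl ether, and which avoids the base-induced retro-oxa-Michael opening that would racemise C2''.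

**Compound list**
1 | methyl 4-hydroxybenzoate | COC(=O)c1ccc(O)cc1 | starting material
2 | 4-fluoro-3-methoxybenzaldehyde | COc1cc(C=O)ccc1F | starting material
3 | methyl 4-(4-formyl-2-methoxyphenoxy)benzoate | COC(=O)c1ccc(Oc2ccc(C=O)cc2OC)cc1 | intermediate
4 | methyl 4-[4-(formyloxy)-2-methoxyphenoxy]benzoate (aryl formate, not isolated) | COC(=O)c1ccc(Oc2ccc(OC=O)cc2OC)cc1 | intermediate
5 | methyl 4-(4-hydroxy-2-methoxyphenoxy)benzoate | COC(=O)c1ccc(Oc2ccc(O)cc2OC)cc1 | intermediate
6 | paeonol (2'-hydroxy-4'-methoxyacetophenone) | CC(=O)c1ccc(OC)cc1O | starting material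
7 | 1-(2-hydroxy-4-methoxyphenyl)-3-[4-(4-hydroxy-2-methoxyphenoxy)phenyl]propane-1,3-dione (not isolated) | COc1ccc(C(=O)CC(=O)c2ccc(Oc3ccc(O)cc3OC)cc2)c(O)c1 | intermediate
8 | 2-[4-(4-hydroxy-2-methoxyphenoxy)phenyl]-7-methoxy-4H-chromen-4-one | COc1ccc2c(=O)cc(-c3ccc(Oc4ccc(O)cc4OC)cc3)oc2c1 | intermediate
9 | 2-[4-(5-acetyl-4-hydroxy-2-methoxyphenoxy)phenyl]-7-methoxy-4H-chromen-4-one | COc1ccc2c(=O)cc(-c3ccc(Oc4cc(C(C)=O)c(O)cc4OC)cc3)oc2c1 | intermediate
10 | (E)-3-(dimethylamino)-1-{2-hydroxy-4-methoxy-5-[4-(7-methoxy-4-oxo-4H-chromen-2-yl)phenoxy]phenyl}prop-2-en-1-one (enaminone, not isolated) | COc1ccc2c(=O)cc(-c3ccc(Oc4cc(C(=O)/C=C/N(C)C)c(O)cc4OC)cc3)oc2c1 | intermediate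
11 | 7-methoxy-2-{4-[(7-methoxy-4-oxo-4H-chromen-6-yl)oxy]phenyl}-4H-chromen-4-one | COc1ccc2c(=O)cc(-c3ccc(Oc4cc5c(=O)ccoc5cc4OC)cc3)oc2c1 | intermediate
12 | 4-acetoxyphenylboronic acid | CC(=O)Oc1ccc(B(O)O)cc1 | starting material
13 | (S)-4-{7-methoxy-6-[4-(7-methoxy-4-oxo-4H-chromen-2-yl)phenoxy]-4-oxochroman-2-yl}phenyl acetate (5,5''-dideoxy 4'''-acetate) | COc1ccc2c(=O)cc(-c3ccc(Oc4c(OC)cc5c(c4)C(=O)C[C@@H](c4ccc(OC(C)=O)cc4)O5)cc3)oc2c1 | intermediate
14 | 5,5''-bis(trifluoroacetate) of 15 (not isolated) | COc1cc(OC(=O)C(F)(F)F)c2c(=O)cc(-c3ccc(Oc4c(OC)cc5c(c4OC(=O)C(F)(F)F)C(=O)C[C@@H](c4ccc(OC(C)=O)cc4)O5)cc3)oc2c1 | intermediate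
15 | (S)-4-{5-hydroxy-6-[4-(5-hydroxy-7-methoxy-4-oxo-4H-chromen-2-yl)phenoxy]-7-methoxy-4-oxochroman-2-yl}phenyl acetate | COc1cc(O)c2c(=O)cc(-c3ccc(Oc4c(OC)cc5c(c4O)C(=O)C[C@@H](c4ccc(OC(C)=O)cc4)O5)cc3)oc2c1 | intermediate
16 | (S)-5-hydroxy-6-[4-(5-hydroxy-7-methoxy-4-oxo-4H-chromen-2-yl)phenoxy]-2-(4-hydroxyphenyl)-7-methoxychroman-4-one | COc1cc(O)c2c(=O)cc(-c3ccc(Oc4c(OC)cc5c(c4O)C(=O)C[C@@H](c4ccc(O)cc4)O5)cc3)oc2c1 | target

Total step count: 8
Longest linear sequence: 8 steps (1 and 2 to 16)

**Steps most likely to fail**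

Step 7. The second metalation, at C5''–H next to the aryloxy-bearing C6'', may stall after the first hydroxylation. The trivalent iodine oxidant may also attack the enol of the C4'' ketone, giving oxygenation at C3'' or dehydrogenation of ring C''. Hot trifluoroacetic acid may open and reclose ring C'' and so erode the enantiomeric purity. The fallback sets out from bis-chromone 11 and applies the same ruthenium-catalysed hydroxylation there. Both peri C–H bonds then belong to chromone-type ketones, the directly precedented case, and there is no enolisable CH2 and no stereocentre during the oxidation. This should give, via the 5,5''-bis(trifluoroacetate) of the bis-chromone F1, the 5,5''-dihydroxy bis-chromone F2. Asymmetric conjugate addition of 12 to F2 under the conditions of step 6 then gives 15, where the fallback rejoins the route; the chelated 5''-OH should make the chromone a better acceptor.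

Step 6. Insertion into the electron-rich chromone, which carries oxygen donors at C6'' and C7'', may be slower than protodeboronation of 12, or the facial discrimination may be insufficient. The fallback sets out from acetophenone 9 and replaces asymmetric catalysis by racemic ring closure and resolution. Claisen–Schmidt condensation of 9 with 4-(methoxymethoxy)benzaldehyde (KOH, EtOH, rt) should give the 2'-hydroxychalcone F3. Oxa-Michael closure (NaOAc, EtOH, reflux) gives the racemic MOM-protected flavanone F4, and HCl in MeOH at rt gives the racemic 4'''-hydroxyflavanone F5. Ac2O in pyridine gives the racemic 4'''-acetate F6. Preparative HPLC on a chiral stationary phase then separates 13, where the route resumes, from the (R)-enantiomer F7.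

Step 3. The intermolecular acylation may stay incomplete, because ester 5 reacts as an aggregated lithium phenoxide and self-condensation of 6 competes. The fallback sets out from 5 and makes the same C–C bond by intramolecular acyl transfer. Saponification (LiOH, THF/H2O) gives 4-(4-hydroxy-2-methoxyphenoxy)benzoic acid F8, and Ac2O in pyridine with aqueous work-up gives the acetoxy acid F9. (COCl)2 with catalytic DMF gives the acid chloride F10, which acylates 6 in pyridine to the aryl ester F11. KOH in pyridine at 50 °C then brings about the Baker–Venkataraman O-to-C acyl shift and cleaves the aryl acetate, giving diketone 7. Cyclodehydration as in step 3 rejoins the route at 8.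

**Further compounds**
F1 | step 7 | 5,5''-bis(trifluoroacetate) of the bis-chromone | COc1cc(OC(=O)C(F)(F)F)c2c(=O)cc(-c3ccc(Oc4c(OC)cc5occc(=O)c5c4OC(=O)C(F)(F)F)cc3)oc2c1
F2 | step 7 | 5-hydroxy-2-{4-[(5-hydroxy-7-methoxy-4-oxo-4H-chromen-6-yl)oxy]phenyl}-7-methoxy-4H-chromen-4-one | COc1cc(O)c2c(=O)cc(-c3ccc(Oc4c(OC)cc5occc(=O)c5c4O)cc3)oc2c1
F3 | step 6 | (E)-1-{2-hydroxy-4-methoxy-5-[4-(7-methoxy-4-oxo-4H-chromen-2-yl)phenoxy]phenyl}-3-[4-(methoxymethoxy)phenyl]prop-2-en-1-one | COCOc1ccc(/C=C/C(=O)c2cc(Oc3ccc(-c4cc(=O)c5ccc(OC)cc5o4)cc3)c(OC)cc2O)cc1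
F4 | step 6 | racemic 7-methoxy-2-[4-(methoxymethoxy)phenyl]-6-[4-(7-methoxy-4-oxo-4H-chromen-2-yl)phenoxy]chroman-4-one | COCOc1ccc(C2CC(=O)c3cc(Oc4ccc(-c5cc(=O)c6ccc(OC)cc6o5)cc4)c(OC)cc3O2)cc1
F5 | step 6 | racemic 2-(4-hydroxyphenyl)-7-methoxy-6-[4-(7-methoxy-4-oxo-4H-chromen-2-yl)phenoxy]chroman-4-one | Oc1ccc(C2CC(=O)c3cc(Oc4ccc(-c5cc(=O)c6ccc(OC)cc6o5)cc4)c(OC)cc3O2)cc1
F6 | step 6 | racemic 4-{7-methoxy-6-[4-(7-methoxy-4-oxo-4H-chromen-2-yl)phenoxy]-4-oxochroman-2-yl}phenyl acetate | CC(=O)Oc1ccc(C2CC(=O)c3cc(Oc4ccc(-c5cc(=O)c6ccc(OC)cc6o5)cc4)c(OC)cc3O2)cc1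
F7 | step 6 | (R)-4-{7-methoxy-6-[4-(7-methoxy-4-oxo-4H-chromen-2-yl)phenoxy]-4-oxochroman-2-yl}phenyl acetate | COc1ccc2c(=O)cc(-c3ccc(Oc4c(OC)cc5c(c4)C(=O)C[C@H](c4ccc(OC(C)=O)cc4)O5)cc3)oc2c1
F8 | step 3 | 4-(4-hydroxy-2-methoxyphenoxy)benzoic acid | OC(=O)c1ccc(Oc2ccc(O)cc2OC)cc1
F9 | step 3 | 4-(4-acetoxy-2-methoxyphenoxy)benzoic acid | CC(=O)Oc1ccc(Oc2ccc(C(=O)O)cc2)c(OC)c1
F10 | step 3 | 4-(4-acetoxy-2-methoxyphenoxy)benzoyl chloride | CC(=O)Oc1ccc(Oc2ccc(C(=O)Cl)cc2)c(OC)c1
F11 | step 3 | 2-acetyl-5-methoxyphenyl 4-(4-acetoxy-2-methoxyphenoxy)benzoate | COc1ccc(C(C)=O)c(OC(=O)c2ccc(Oc3ccc(OC(C)=O)cc3OC)cc2)c1
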